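If I am to say what south-east holds when its flask is warmed, I need two times, because the earlier runs stay cold and the heat is a guess: how fast starting material goes at 5 °C, and how long the flask stays there.

| flask | starting material | temperature | remark | time |
|---|---|---|---|---|
| winter | 0.33 M | 5 °C | run made earlier |  |
| south-east | 0.30 M |  | at 5 °C until 8.0 h, from then on at 35 °C | 15 h |
| north | 0.60 M |  | at 5 °C throughout | 15 h |

winter run (percent of the starting material charged)

| time / h | ring / % | starting material / % |
|---|---|---|
| 0.500 | 13.2 | 85.8 |
| 1.33 | 30.3 | 67.0 |
| 2.50 | 48.7 | 48.3 |
| 4.00 | 64.3 | 32.0 |
| 5.00 | 71.0 | 25.1 |

(standard deviation of a reading: 0.3 percentage points)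

* the winner by amount of ring, in percent of the starting material charged; "neither" if no more than 2 percentage points parts them (south-east / north / neither)
* how much ring is there at the end, in percent of the starting material charged: south-east
* how much ring is there at the end, in percent of the starting material charged: north

- the numbers in the tables scatter with a standard deviation of 0.3 percentage points
- the earlier runs do not show what temperature does; that part of a forecast is a guess

From the last winter reading, 25.1% at 5.00 h, I read the cold half-life, the time in which c(starting material) halves at 5 °C if its fall is taken as first order: 2.51 h. The cold stretch of south-east, 8.0 h, is longer than that, by a factor of 3.19, so I expect 11.0% of the charge to meet the heat as starting material. Whether the end then follows kinetic or thermodynamic control I cannot read from these runs, so I commit to that remainder and to no winner.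

The forecast answers south-east, with 92% for south-east and 86% for north, and its words are: “About 13% remains at 8 h, and warming finishes it”. Its remainder differs from my 11.0%.

The flasks give 87.5% of ring in south-east and 86.7% in north, a gap of 0.80 percentage points, so the answer is neither.

    starting material ⇌ ring (K = 17.0, k = 0.00470 min⁻¹, Ea = 79.0 kJ mol⁻¹, ΔH = −9.00 kJ mol⁻¹)
    2 starting material → open dimer (k = 5.90 × 10⁻⁴ M⁻¹ min⁻¹, Ea = 65.0 kJ mol⁻¹)
    (constants at 5 °C)

At 8.00 h, the change of temperature, south-east holds 13.4% starting material, where I reckoned 11.0% for that moment. At 15.0 h the same flask still holds 7.49%. The neighbouring flask is south-east read at 4.0 h, still in the cold, which is 1.59 cold half-lives, so the same reckoning gives 33.1% starting material. That flask holds 32.5% starting material beside 64.2% ring.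

Readings and results were computed on assumed constants, and the scatter is random.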